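## The problem

Compound 12 is an aryl tert-alkyl ether in which O-2 of honokiol (the hydroxyl ortho to the biaryl bond) is bonded to C4 of a trans-fused eudesmane (rings A and B) that also carries a free tertiary carbinol, C11, on the C7 side chain. The terpene half has four stereocentres: quaternary C10 (β-methyl), C5 (α-H), C7 (β, equatorial hydroxypropyl group) and fully substituted C4 (α, equatorial aryloxy group; β, axial methyl group syn to the C10 methyl). C5, C7 and C10 are locked together in the rigid decalin and are best bought as a set; C4 can then be set last under their control, because the axial C10 methyl shields the β face of C4. The C4–O bond is the hard one: the carbon is tertiary and neopentyl-like, the oxygen belongs to a hindered ortho-arylphenol, displacement with inversion is not available, and the finished ether ionises readily in acid. The two allyl groups, the free phenol, the elimination-prone C11 carbinol and the need to tell the two honokiol hydroxyls apart restrict the end game to mild finishing steps. The enabling feature is the shape of ring A seen from ring B: a two-carbon arm on C10 (C1–C2) and an isopropenyl-type arm on C5 (C3, C4 and C15), trans-diequatorial, which is the substitution pattern of elemol 1, a terpene that holds all fifteen carbons and the C5, C7 and C10 centres and lacks only the C2–C3 bond. With C2 as an aldehyde the two arms form a 5-methylhex-5-enal, the substrate of a type 2 carbonyl-ene closure. That closure makes C2–C3 and leaves the C4 exocyclic methylene, the latent C4 cation needed for the ether.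

## Retrosynthesis

**12 from 11 (two O–Si bonds).** Both remaining hydroxyls are carried as silyl ethers to the end. Fluoride is the one deprotection that spares the tertiary aryl ether (no acid), the allyl groups (no hydrogenolysis, no strong base) and all stereocentres. The precursor 11 is no simpler, but the forward step is routine.

**11 from 8 and 10 (the C4–O bond).** Cutting on the terpene side gives a C4 cation, whose stable equivalent is the exocyclic alkene 8, and the phenol 10. The neighbouring cut, on the aryl side, would need a C4 alkoxide, an activated halobenzene and a later biaryl construction; it costs several more steps and is kept as the reserve. The chosen cut brings in honokiol 9 whole and lets the C10 methyl set C4. The forward reaction must protonate only the 1,1-disubstituted alkene, capture the cation on the α face under kinetic control, and leave the silyl ethers intact.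

**10 from 9 (one O–Si bond).** Honokiol 9 is commercial; only O-4' has to be blocked so that O-2 is the sole nucleophile.

**8 from 6 through 7 (C2–H back to C2–O).** A hydroxyl is added retrosynthetically at C2. It serves no purpose in 12, but it is what makes ring A closable from an aldehyde. Its removal costs two steps and touches no stereocentre of consequence.

**6 from 5 (the C2–C3 bond, key step).** This cut opens ring A between two arms that already sit on C10 and C5 with the right relative configuration, so the ring closure creates no ring-fusion stereocentre. Cutting C5–C10 (transannular closure) or C1–C10 and C4–C5 (annulation) would each require stereocentres to be made. The precursor 5 is monocyclic and holds all fifteen carbons. The forward reaction must form the bond and deliver the alkene to the exocyclic C4(15) position.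

**5 from 4, 4 from 2 through 3, 2 from 1.** The aldehyde comes from the primary alcohol 4, and 4 from anti-Markovnikov hydroboration of the vinyl group of 2 by way of the boronate 3. The only demand is chemoselectivity for the vinyl over the isopropenyl group. Compound 2 is elemol 1 with its tertiary hydroxyl silylated.

## Roads not taken

Alternative 1: Biomimetic transannular cyclisation of hedycaryol A1 with interception by the phenol.
- *Cut:* C5–C10 and C4–O together.
- *Forward step:* protonation of A1 at C1, attack of the C4=C5 alkene on the C10 cation across the ten-membered ring, and capture of the C4 cation by 10. This would give the mono-silyl ether A2, one desilylation from 12.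
- *Merits:* this is the shortest conceivable route. Both rings, two bonds and three stereocentres arise in one operation, and it mirrors the likely biogenesis. In step count it beats the chosen plan.
- *Weak points:* A1 is not an article of commerce, exists as interconverting conformers, and rearranges thermally to 1, so it cannot be made from 1 and needs its own synthesis with C7 set. The cyclisation normally ends by proton loss or hydration, and a hindered phenol must beat both intermolecularly. Ring formation and capture cannot be optimised separately.
- *Comparison:* the chosen plan answers with a stable, purchasable terpene. Its ring closure does not depend on the phenol. Its capture step starts from one defined alkene 8 and can be replaced by a non-cationic reserve route.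

Alternative 2: Bargellini three-component aryloxylation of the C4 nor-ketone A3.
- *Cut:* C4–O and C4–C15.
- *Forward step:* A3, chloroform and NaOH form a trichloromethyl carbinol that closes to a gem-dichloroepoxide, which the phenoxide of 2-bromo-4-chlorophenol A4 opens at C4 with inversion. This would give the α-aryloxy acid A5.
- *Merits:* the C4–O bond is made irreversibly and stereospecifically, without a free cation. There is no elimination and no risk to C5, and a monocyclic phenol removes the honokiol regiochemistry question. In certainty of C4 control it is better than the chosen plan.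
- *Weak points:* A3 has to be made by cutting C15 off an alkene such as 8, only to put it back as a carboxyl group. Turning CO2H into CH3 at a neopentyl position takes three or four steps. The biaryl bond and both allyl groups still have to be installed. A hindered ortho-bromophenoxide attacking a tertiary carbon next to the ring fusion stretches the reaction beyond its usual substrates.
- *Comparison:* the chosen plan answers with C15 at the right oxidation level throughout, honokiol bought whole, and about half the step count.

Alternative 3: Robinson annulation of dihydrocarvone A6 to (+)-α-cyperone A8, then relay.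
- *Cut:* C1–C10 and C4=C5 of ring A.
- *Forward step:* the imine of A6 with a chiral primary benzylic amine auxiliary adds through its enamine tautomer to ethyl vinyl ketone A7, and aldol condensation closes ring A to give A8.
- *Merits:* the starting material is cheap and scalable, the annulation is proven, and C10 is set under auxiliary control. In cost and scale it is better than the chosen plan.
- *Weak points:* A8 has the wrong functionality. The C3 ketone must be removed, the C4=C5 alkene must become a 5α-H ring fusion with a C4 exocyclic alkene, and the isopropenyl group must be hydrated to the C11 carbinol in the presence of the ring alkene. That is a long relay before an intermediate like 8 is reached, and C5 has to be set along the way.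
- *Comparison:* the chosen plan answers with C5, C11–OH and the C3 oxidation level already correct in 1. Its only surplus function is the C2 hydroxyl, which takes two steps to erase.

Key step: step 4

Assumption: eudesmane numbering is used for all terpene compounds, including the 2,3-seco (elemane) ones; elemol is taken to be purchasable as the natural (−)-enantiomer drawn as 1; the C2 configuration of 6 and 7 is left open because that centre is removed in step 6.

## Route

Step 1
Reactants: 1 (−)-elemol
Product: 2 11-(triethylsilyloxy)elema-1,3-diene
Conditions: TESOTf, 2,6-lutidine, CH2Cl2, −78 → 0 °C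
Reagents that add atoms: triethylsilyl trifluoromethanesulfonate, CC[Si](CC)(CC)OS(=O)(=O)C(F)(F)F
Why: Silylation of a hindered tertiary alcohol with a silyl triflate and a hindered pyridine base is standard; the masked C11 oxygen will neither consume Me2AlCl in step 4 nor ionise in step 8, and no stereocentre is touched.

Step 2
Reactants: 2 11-(triethylsilyloxy)elema-1,3-diene
Product: 4 11-(triethylsilyloxy)elem-3-en-2-ol, via B-alkyl catecholborane 3 (not isolated)
Conditions: Rh(PPh3)3Cl (2 mol %), catecholborane, THF, 0 °C → rt; then NaOH, H2O2, EtOH/H2O, 0 °C → rt
Reagents that add atoms: catecholborane, [H]B1Oc2ccccc2O1; hydrogen peroxide, OO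
Why: Rhodium-catalysed hydroboration is much faster for monosubstituted than for 1,1-disubstituted alkenes and places boron on the terminal carbon, so the vinyl group should react and the isopropenyl group should not; uncatalysed dialkylboranes do not separate a neopentyl-type vinyl from an isopropenyl group reliably, which is why the catalysed variant is chosen. Alkaline peroxide then replaces the boron of 3 by the hydroxyl oxygen of 4 with the carbon skeleton unchanged, the catecholate being lost.

Step 3
Reactants: 4 11-(triethylsilyloxy)elem-3-en-2-ol
Product: 5 11-(triethylsilyloxy)elem-3-en-2-al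
Conditions: Dess–Martin periodinane, CH2Cl2, 0 °C → rt
Reagents that add atoms: none
Why: Dess–Martin oxidation of a primary alcohol stops at the aldehyde under near-neutral conditions; the aldehyde has a quaternary β-carbon and no α-stereocentre, so neither epimerisation nor elimination is possible, and it is used directly.

Step 4
Reactants: 5 11-(triethylsilyloxy)elem-3-en-2-al
Product: 6 11-(triethylsilyloxy)eudesm-4(15)-en-2-ol
Conditions: Me2AlCl (1.5–2 equiv), CH2Cl2, −78 → 0 °C; aq. NaHCO3 quench
Reagents that add atoms: none
Why: Me2AlCl binds the aldehyde oxygen, the terminal carbon of the isopropenyl group (C3) attacks C2, and a hydrogen of the isopropenyl methyl (C15) passes to oxygen, either in concert or through a short-lived C4 cation whose aluminium alkoxide takes the proton by a 1,5-shift; the methyl groups on aluminium destroy any HCl, so no protic acid reaches the product. The closest known reaction type is the Me2AlCl-promoted type 2 carbonyl-ene cyclisation of 5-methylhex-5-enals to 3-methylenecyclohexanols. Ring A closes as a six-membered ring, 6-exo with respect to the carbonyl and 6-endo with respect to the alkene, the tether being attached to the central carbon of the ene unit; the two reacting arms are already trans-diequatorial on ring B, so the trans-decalin results and C5, C7 and C10 are untouched. The only new stereocentre is the C2 carbinol: in the chair transition state the oxygen reaches the C15 hydrogen only from the axial β position, syn to the C10 methyl, so the axial alcohol, its epimer from a stepwise path, or a mixture may result, and all are acceptable because C2 is deoxygenated in steps 5 and 6. The selectivity that matters is regiochemical, proton loss from C15 and not from C3 or C5, and the intramolecular hydrogen transfer to oxygen secures it; a minor amount of the 3-ene isomer would still lead to the same C4 cation in step 8. No other alkene or carbonyl group is present, and the tertiary silyl ether should be stable to Me2AlCl at low temperature.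

Step 5
Reactants: 6 11-(triethylsilyloxy)eudesm-4(15)-en-2-ol
Product: 7 O-[11-(triethylsilyloxy)eudesm-4(15)-en-2-yl] S-methyl dithiocarbonate
Conditions: NaH, imidazole (cat.), THF, 0 °C → rt; CS2; then MeI
Reagents that add atoms: carbon disulfide, S=C=S; iodomethane, CI
Why: Xanthate formation from a secondary alkoxide is the first half of a Barton–McCombie deoxygenation; the silyl ether and the exocyclic alkene are inert to NaH, CS2 and MeI.

Step 6
Reactants: 7 O-[11-(triethylsilyloxy)eudesm-4(15)-en-2-yl] S-methyl dithiocarbonate
Product: 8 11-(triethylsilyloxy)eudesm-4(15)-ene
Conditions: Bu3SnH, AIBN (cat.), toluene, 100 °C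
Reagents that add atoms: none
Why: Barton–McCombie radical deoxygenation; the secondary C2 radical is homoallylic, but its 3-exo closure onto C4 is reversible and could only lead on to a less stable primary radical, so hydrogen transfer from tin to C2 should prevail. The C2 centre is erased and the hindered exocyclic alkene should not be hydrostannylated.

Step 7
Reactants: 9 honokiol
Product: 10 4'-O-(triisopropylsilyl)honokiol
Conditions: TIPSCl (1.0 equiv), imidazole, CH2Cl2, 0 °C
Reagents that add atoms: chlorotriisopropylsilane, CC(C)[Si](Cl)(C(C)C)C(C)C
Why: Silylation of a phenol with a bulky chlorosilane and imidazole; O-4' is flanked only by a benzylic CH2 and is slightly more acidic, whereas O-2 lies in the cleft of the twisted biaryl, so the bulky silyl group should go to O-4'. The regioisomer and the bis-ether would be removed by chromatography and returned to 9 with fluoride. The silyl group also keeps the hydroxyl ortho to an allyl group from closing to a dihydrobenzofuran under the acid of step 8.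

Step 8
Reactants: 8 11-(triethylsilyloxy)eudesm-4(15)-ene; 10 4'-O-(triisopropylsilyl)honokiol
Product: 11 4α-[4'-O-(triisopropylsilyl)honokiol-2-yloxy]-11-(triethylsilyloxy)eudesmane
Conditions: TfOH (10 mol %), threefold excess of the phenol, CH2Cl2, −78 → −40 °C; Et3N quench at −78 °C
Reagents that add atoms: none
Why: Brønsted-acid-catalysed Markovnikov addition of a phenol to a 1,1-disubstituted alkene, the reaction that gives aryl tert-butyl ethers from isobutene at low temperature; only the exocyclic alkene is protonated (at C15), since the allyl groups would give secondary cations. The C4 cation is captured on the α (equatorial) face because the β face is blocked by the syn-axial C10 methyl, the same preference seen when 4(15)-eudesmenes are hydrated to 4α-ols, and this sets C4. Low temperature, excess phenol and a cold basic quench keep the addition under kinetic control.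

Step 9
Reactants: 11 4α-[4'-O-(triisopropylsilyl)honokiol-2-yloxy]-11-(triethylsilyloxy)eudesmane
Product: 12 4α-(honokiol-2-yloxy)eudesman-11-ol (target)
Conditions: TBAF, THF, 0 → 40 °C
Reagents that add atoms: none
Why: Fluoride cleaves both Si–O bonds, the aryl silyl ether quickly and the tertiary triethylsilyl ether on gentle warming; the conditions are non-acidic, so the tertiary aryl ether, the allyl groups and all four stereocentres should be unaffected.

## Compound list

1 | (−)-elemol, 2-[(1R,3S,4S)-4-ethenyl-4-methyl-3-(prop-1-en-2-yl)cyclohexyl]propan-2-ol (elema-1,3-dien-11-ol; 5α-H, 7β side chain, 10β-methyl) | C=C[C@]1(C)CC[C@@H](C(C)(C)O)C[C@H]1C(C)=C | starting material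
2 | 11-(triethylsilyloxy)elema-1,3-diene (elemol triethylsilyl ether, configuration of 1) | C=C[C@]1(C)CC[C@@H](C(C)(C)O[Si](CC)(CC)CC)C[C@H]1C(C)=C | intermediate
3 | 2-(1,3,2-benzodioxaborol-2-yl)-11-(triethylsilyloxy)elem-3-ene (B-alkyl catecholborane, not isolated) | O1c2ccccc2OB1CC[C@]1(C)CC[C@@H](C(C)(C)O[Si](CC)(CC)CC)C[C@H]1C(C)=C | intermediate
4 | 11-(triethylsilyloxy)elem-3-en-2-ol (primary alcohol on the former vinyl group) | OCC[C@]1(C)CC[C@@H](C(C)(C)O[Si](CC)(CC)CC)C[C@H]1C(C)=C | intermediate
5 | 11-(triethylsilyloxy)elem-3-en-2-al | O=CC[C@]1(C)CC[C@@H](C(C)(C)O[Si](CC)(CC)CC)C[C@H]1C(C)=C | intermediate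
6 | 11-(triethylsilyloxy)eudesm-4(15)-en-2-ol (trans-decalin, 5α-H, 7β side chain, 10β-methyl; C2 carbinol as formed) | C=C1CC(O)C[C@]2(C)CC[C@@H](C(C)(C)O[Si](CC)(CC)CC)C[C@H]21 | intermediate
7 | O-[11-(triethylsilyloxy)eudesm-4(15)-en-2-yl] S-methyl dithiocarbonate (C2 as in 6) | C=C1CC(OC(=S)SC)C[C@]2(C)CC[C@@H](C(C)(C)O[Si](CC)(CC)CC)C[C@H]21 | intermediate
8 | 11-(triethylsilyloxy)eudesm-4(15)-ene (β-eudesmol triethylsilyl ether; 5α-H, 7β side chain, 10β-methyl) | C=C1CCC[C@]2(C)CC[C@@H](C(C)(C)O[Si](CC)(CC)CC)C[C@H]21 | intermediate
9 | honokiol, 3',5-di(prop-2-en-1-yl)biphenyl-2,4'-diol | C=CCc1ccc(O)c(-c2ccc(O)c(CC=C)c2)c1 | starting material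
10 | 4'-O-(triisopropylsilyl)honokiol, 3',5-diallyl-4'-(triisopropylsilyloxy)biphenyl-2-ol | C=CCc1ccc(O)c(-c2ccc(O[Si](C(C)C)(C(C)C)C(C)C)c(CC=C)c2)c1 | intermediate
11 | 4α-[4'-O-(triisopropylsilyl)honokiol-2-yloxy]-11-(triethylsilyloxy)eudesmane (4β-methyl, 5α-H, 7β side chain, 10β-methyl) | C=CCc1ccc(O[C@]2(C)CCC[C@]3(C)CC[C@@H](C(C)(C)O[Si](CC)(CC)CC)C[C@H]32)c(-c2ccc(O[Si](C(C)C)(C(C)C)C(C)C)c(CC=C)c2)c1 | intermediate
12 | 4α-(honokiol-2-yloxy)eudesman-11-ol, terpene part (1R,4aR,7R,8aR) in decalin numbering (4α-aryloxy, 4β-methyl, 5α-H, 7β-(2-hydroxypropan-2-yl), 10β-methyl) | C=CCc1ccc(O[C@]2(C)CCC[C@]3(C)CC[C@@H](C(C)(C)O)C[C@H]32)c(-c2ccc(O)c(CC=C)c2)c1 | target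

## Step count and risks

Total step count: 9. Longest linear sequence: 8 steps (steps 1–6, 8 and 9, from 1 to 12); step 7 is a one-step side branch from 9.

**Step 8 (addition of the phenol to C4), the least certain step.** The C4 cation may lose a proton to the 3-ene or 4-ene faster than the hindered phenol captures it, or the ether may ionise again, because the addition is an equilibrium that only low temperature holds on the ether side. Reprotonation of a 4(5)-ene would also endanger the C5 configuration, ortho C-alkylation of the phenol may compete, and the acid may strip the triethylsilyl group from C11 and so open the way to ionisation there.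

Fallback: this sets out from 8 and returns to the route at 12, with the C4–O bond made before the arene is attached. Oxymercuration–demercuration of 8 (Hg(OAc)2, THF/H2O; then NaBH4, NaOH) should give 11-(triethylsilyloxy)eudesman-4α-ol F6 with the hydroxyl delivered to the α face. The potassium alkoxide of F6 (KH, 18-crown-6, THF) would displace fluoride from commercial 2-bromo-4-chloro-1-fluorobenzene at 60 °C to give the 2-bromo-4-chlorophenyl ether F7. Suzuki–Miyaura coupling at the bromide with commercial (3-chloro-4-hydroxyphenyl)boronic acid (Pd(dppf)Cl2, K3PO4, dioxane/H2O) would give the dichlorobiaryl ether F8. Twofold coupling of the aryl chlorides with allylboronic acid pinacol ester (Pd(OAc)2, XPhos, K3PO4, THF/H2O) would give 4α-(honokiol-2-yloxy)-11-(triethylsilyloxy)eudesmane F9, and TBAF would then give 12.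

**Step 4 (key step).** After the C2–C3 bond forms, the C4 cation may be captured by chloride or lose a ring proton instead of passing the C15 hydrogen to oxygen. The oxygen reaches that hydrogen only from the axial position syn to the C10 methyl, so the concerted path is sterically burdened.

Fallback: this sets out from 4 and returns at 6; the same C2–C3 bond is made by an allylmetal addition. Ene-type chlorination of the isopropenyl group of 4 (NaOCl, CeCl3·7H2O, CH2Cl2/H2O, 0 °C) would give 15-chloro-11-(triethylsilyloxy)elem-3-en-2-ol F2. Dess–Martin oxidation would give 15-chloro-11-(triethylsilyloxy)elem-3-en-2-al F3. Intramolecular Nozaki–Hiyama allylation (CrCl2, divalent chromium, with LiI in THF) would close ring A to 6; either terminus of the 2-substituted allyl unit gives the same methylenecyclohexanol.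

**Step 2 (hydroboration of the vinyl group only).** The isopropenyl group may be hydroborated as well, through an uncatalysed background reaction of borane formed from catecholborane, while the vinyl group on quaternary C10 is shielded.

Fallback: this sets out from 2 and returns at 4. Platinum-catalysed hydrosilylation (Pt2[(CH2=CHSiMe2)2O]3, zerovalent platinum, with (EtO)3SiH in toluene) strongly prefers monosubstituted alkenes and would give 2-(triethoxysilyl)-11-(triethylsilyloxy)elem-3-ene F1. Tamao oxidation (H2O2, KF, KHCO3, THF/MeOH) would convert F1 into 4.

**Step 7 (silylation of one hydroxyl of honokiol).** Silylation may occur at O-2 or at both oxygens, because both hydroxyls are mono-ortho-substituted phenols of nearly equal acidity.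

Fallback: this bypasses 9; it sets out from commercial 2-allyl-4-bromophenol in place of 9 and returns at 10, with the regiochemistry fixed by construction. Silylation (TIPSCl, imidazole) would give (2-allyl-4-bromophenoxy)triisopropylsilane F4. Suzuki–Miyaura coupling with commercial (5-chloro-2-hydroxyphenyl)boronic acid (Pd(PPh3)4, K2CO3, dioxane/H2O) would give 3'-allyl-5-chloro-4'-(triisopropylsilyloxy)biphenyl-2-ol F5. Coupling of the aryl chloride with allylboronic acid pinacol ester (Pd(OAc)2, XPhos, K3PO4, THF/H2O) would give 10.

## Further compounds

F1 | step 2 | 2-(triethoxysilyl)-11-(triethylsilyloxy)elem-3-ene | CCO[Si](OCC)(OCC)CC[C@]1(C)CC[C@@H](C(C)(C)O[Si](CC)(CC)CC)C[C@H]1C(C)=C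
F2 | step 4 | 15-chloro-11-(triethylsilyloxy)elem-3-en-2-ol | OCC[C@]1(C)CC[C@@H](C(C)(C)O[Si](CC)(CC)CC)C[C@H]1C(=C)CCl
F3 | step 4 | 15-chloro-11-(triethylsilyloxy)elem-3-en-2-al | O=CC[C@]1(C)CC[C@@H](C(C)(C)O[Si](CC)(CC)CC)C[C@H]1C(=C)CCl
F4 | step 7 | (2-allyl-4-bromophenoxy)triisopropylsilane | C=CCc1cc(Br)ccc1O[Si](C(C)C)(C(C)C)C(C)C
F5 | step 7 | 3'-allyl-5-chloro-4'-(triisopropylsilyloxy)biphenyl-2-ol | Oc1ccc(Cl)cc1-c1ccc(O[Si](C(C)C)(C(C)C)C(C)C)c(CC=C)c1
F6 | step 8 | 11-(triethylsilyloxy)eudesman-4α-ol | O[C@]1(C)CCC[C@]2(C)CC[C@@H](C(C)(C)O[Si](CC)(CC)CC)C[C@H]21
F7 | step 8 | 4α-(2-bromo-4-chlorophenoxy)-11-(triethylsilyloxy)eudesmane | Clc1ccc(O[C@]2(C)CCC[C@]3(C)CC[C@@H](C(C)(C)O[Si](CC)(CC)CC)C[C@H]32)c(Br)c1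
F8 | step 8 | 4α-(3',5-dichloro-4'-hydroxybiphenyl-2-yloxy)-11-(triethylsilyloxy)eudesmane | Clc1ccc(O[C@]2(C)CCC[C@]3(C)CC[C@@H](C(C)(C)O[Si](CC)(CC)CC)C[C@H]32)c(-c2ccc(O)c(Cl)c2)c1
F9 | step 8 | 4α-(honokiol-2-yloxy)-11-(triethylsilyloxy)eudesmane | C=CCc1ccc(O[C@]2(C)CCC[C@]3(C)CC[C@@H](C(C)(C)O[Si](CC)(CC)CC)C[C@H]32)c(-c2ccc(O)c(CC=C)c2)c1
A1 | alternative 1 | (E,E)-hedycaryol | C/C1=C\CC/C(C)=C/C[C@@H](CC1)C(C)(C)O
A2 | alternative 1 | 4'-O-(triisopropylsilyl) ether of 12 | C=CCc1ccc(O[C@]2(C)CCC[C@]3(C)CC[C@@H](C(C)(C)O)C[C@H]32)c(-c2ccc(O[Si](C(C)C)(C(C)C)C(C)C)c(CC=C)c2)c1
A3 | alternative 2 | 11-hydroxy-15-noreudesman-4-one | O=C1CCC[C@]2(C)CC[C@@H](C(C)(C)O)C[C@H]21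
A4 | alternative 2 | 2-bromo-4-chlorophenol | Oc1ccc(Cl)cc1Br
A5 | alternative 2 | 4α-(2-bromo-4-chlorophenoxy)-11-hydroxyeudesman-15-oic acid | Clc1ccc(O[C@]2(C(=O)O)CCC[C@]3(C)CC[C@@H](C(C)(C)O)C[C@H]32)c(Br)c1
A6 | alternative 3 | (5R)-dihydrocarvone (C2 epimers) | CC1CC[C@@H](C(C)=C)CC1=O
A7 | alternative 3 | ethyl vinyl ketone | CCC(=O)C=C
A8 | alternative 3 | (+)-α-cyperone | O=C1CC[C@]2(C)CC[C@@H](C(C)=C)CC2=C1C
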